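Ring A (the acyl ring) is assembled last, on the depside ester. Its pattern (depside carbonyl on ring A carbon 1, hydroxyls on carbons 2 and 4, hydrogens on carbons 3 and 5, 2-oxononyl chain on carbon 6) is the imprint of a 1,1,3-trioxygenated butadiene (carbons 2 to 5) on an alk-2-ynoate (carbons 1 and 6). One thermal Diels–Alder/aromatisation forges the bonds between carbons 1 and 2 and between carbons 5 and 6, closes ring A and installs both phenols. The precursor is the aryl but-2-ynoate of the ring B 4-hydroxyl, with both ketones masked as dioxolanes and the chelated ring B 2-hydroxyl left free (silylated in the flask), so one mild hydrolysis finishes the synthesis.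

Key step: step 13

Remarks on the chemistry
- Ring numbering: in ring A (the acyl ring) carbon 1 carries the depside carbonyl and carbon 6 the 2-oxononyl chain. In ring B (the phenol ring) carbon 1 carries CO2Me, carbon 2 the free hydroxyl, carbon 4 the depside oxygen and carbon 6 the second 2-oxononyl chain.
- The target has no stereocentre. The geometries of the silyl enol ether and of the ketene acetal are left undefined because both are erased.
- Design choice for the precursor: the ring B 2-hydroxyl carries no isolated protecting group. It is hydrogen-bonded to the neighbouring methyl ester, is capped as a trimethylsilyl ether in the flask for the cycloaddition, and is freed in the same work-up. This avoids an acid-labile phenol acetal that would not survive ketalisation of the ring B ketone and would need stronger acid at the end.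
- The diene is assumed to be best made fresh, because it is moisture-sensitive; it is therefore prepared in two steps.

Step 1
Reactants: 1 methyl 3-oxodecanoate
Product: 2 methyl 2-(2-heptyl-1,3-dioxolan-2-yl)acetate
Conditions: HOCH2CH2OH (3 equiv), TsOH·H2O (2 mol %), toluene, reflux, Dean–Stark
Reagents that add atoms: ethylene glycol, OCCO
Why: Acid-catalysed ketalisation with azeotropic removal of water is routine for beta-keto esters and masks the ketone before the hydride and organolithium steps.

Step 2
Reactants: 2 methyl 2-(2-heptyl-1,3-dioxolan-2-yl)acetate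
Product: 4 2-(2-heptyl-1,3-dioxolan-2-yl)acetaldehyde, via aluminium hemiacetal 3 (not isolated)
Conditions: i-Bu2AlH (1.05 equiv), CH2Cl2, −78 °C; MeOH, then aq. KNaC4H4O6
Reagents that add atoms: none
Why: Partial ester reduction with diisobutylaluminium hydride should stop at the aldehyde because the tetrahedral hemiacetal 3, chelated by a ketal oxygen, persists at −78 °C until the quench.

Step 3
Reactants: 4 2-(2-heptyl-1,3-dioxolan-2-yl)acetaldehyde
Product: 5 2-heptyl-2-(prop-2-yn-1-yl)-1,3-dioxolane
Conditions: MeC(O)C(N2)P(O)(OMe)2 (1.3 equiv), K2CO3 (2 equiv), MeOH, 0 °C → rt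
Reagents that add atoms: dimethyl (1-diazo-2-oxopropyl)phosphonate, COP(=O)(OC)C(=[N+]=[N-])C(C)=O
Why: Seyferth–Gilbert homologation in its Ohira–Bestmann form should convert the aldehyde into the terminal alkyne under mild carbonate conditions that leave the ketal untouched.

Step 4
Reactants: 5 2-heptyl-2-(prop-2-yn-1-yl)-1,3-dioxolane
Product: 8 4-(2-heptyl-1,3-dioxolan-2-yl)but-2-ynoic acid, via lithium acetylide 6 (not isolated), via lithium carboxylate 7 (not isolated)
Conditions: n-BuLi (1.05 equiv), THF, −78 °C; CO2 (gas), −78 → 0 °C; cold 1 M aq. HCl to pH 2–3, immediate extraction, used at once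
Reagents that add atoms: carbon dioxide, O=C=O
Why: Deprotonation of the terminal alkyne and carboxylation of the acetylide is the standard entry to alk-2-ynoic acids, and a brief cold acidification should spare the dioxolane.

Step 5
Reactants: 9 methyl orsellinate (methyl 2,4-dihydroxy-6-methylbenzoate)
Product: 10 methyl 2,4-bis(benzyloxy)-6-methylbenzoate
Conditions: BnBr (2.4 equiv), K2CO3 (3 equiv), DMF, 60 °C
Reagents that add atoms: benzyl bromide, BrCc1ccccc1
Why: Williamson etherification with excess reagent and warming should also alkylate the chelated 2-hydroxyl, giving ethers that tolerate amide bases and Lewis acid and later leave by hydrogenolysis.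

Step 6
Reactants: 11 octanoyl chloride
Product: 12 N-methoxy-N-methyloctanamide
Conditions: MeNH(OMe)·HCl (1.1 equiv), K2CO3 (2.5 equiv), EtOAc–H2O, 0 °C → rt
Reagents that add atoms: N,O-dimethylhydroxylamine hydrochloride, CNOC.Cl
Why: Schotten–Baumann acylation should give the Weinreb amide, an acyl donor that stops cleanly at the ketone stage in the next step.

Step 7
Reactants: 10 methyl 2,4-bis(benzyloxy)-6-methylbenzoate; 12 N-methoxy-N-methyloctanamide
Product: 15 methyl 2,4-bis(benzyloxy)-6-(2-oxononyl)benzoate, via benzylic organolithium 13 (not isolated), via tetrahedral lithium adduct 14 (not isolated)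
Conditions: LiN(i-Pr)2 (1.15 equiv), THF, −78 °C; 12 (1.3 equiv), −78 → −40 °C; AcOH, −78 °C, then water
Reagents that add atoms: none
Why: Lateral lithiation of the ortho-toluate followed by Weinreb acylation should give the benzyl ketone, because the chelated adduct 14 does not collapse before the quench and so prevents over-addition and proton transfer to the more acidic product.

Step 8
Reactants: 15 methyl 2,4-bis(benzyloxy)-6-(2-oxononyl)benzoate
Product: 16 methyl 2,4-bis(benzyloxy)-6-[(2-heptyl-1,3-dioxolan-2-yl)methyl]benzoate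
Conditions: TMSOCH2CH2OTMS (2 equiv), TMSOTf (5 mol %), CH2Cl2, −78 → −20 °C; pyridine quench
Reagents that add atoms: 1,2-bis(trimethylsilyloxy)ethane, C[Si](C)(C)OCCO[Si](C)(C)C
Why: Noyori ketalisation at low temperature should protect the ketone without the hot Brønsted acid that could lactonise the ortho keto ester to an isocoumarin.

Step 9
Reactants: 16 methyl 2,4-bis(benzyloxy)-6-[(2-heptyl-1,3-dioxolan-2-yl)methyl]benzoate
Product: 17 methyl 6-[(2-heptyl-1,3-dioxolan-2-yl)methyl]-2,4-dihydroxybenzoate
Conditions: H2 (1 atm), Pd/C (10 wt % palladium on carbon), EtOAc, rt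
Reagents that add atoms: none
Why: Catalytic hydrogenolysis of both benzyl ethers runs under neutral conditions, so the dioxolane and the methyl ester should be unaffected.

Step 10
Reactants: 18 methyl acetoacetate
Product: 19 methyl 3-(trimethylsilyloxy)but-2-enoate
Conditions: TMSCl (1.2 equiv), Et3N (1.3 equiv), hexane, rt; filtration, distillation
Reagents that add atoms: chlorotrimethylsilane, C[Si](C)(C)Cl
Why: O-Silylation of the enolised beta-keto ester (silyl enol ether formation) is the standard first stage of the diene preparation, and its double-bond geometry is lost in the next step.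

Step 11
Reactants: 19 methyl 3-(trimethylsilyloxy)but-2-enoate
Product: 21 1-methoxy-1,3-bis(trimethylsilyloxy)buta-1,3-diene, via lithium dienolate 20 (not isolated)
Conditions: LiN(i-Pr)2 (1.1 equiv), THF, −78 °C; TMSCl (1.2 equiv), −78 → 0 °C; hexane, filtration under argon, used fresh
Reagents that add atoms: chlorotrimethylsilane, C[Si](C)(C)Cl
Why: Gamma-deprotonation to the extended dienolate and O-silylation (silyl ketene acetal formation) should give the bis-silyloxy diene, whose ketene acetal geometry does not matter later.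

Step 12
Reactants: 8 4-(2-heptyl-1,3-dioxolan-2-yl)but-2-ynoic acid; 17 methyl 6-[(2-heptyl-1,3-dioxolan-2-yl)methyl]-2,4-dihydroxybenzoate
Product: 22 methyl 4-{[4-(2-heptyl-1,3-dioxolan-2-yl)but-2-ynoyl]oxy}-6-[(2-heptyl-1,3-dioxolan-2-yl)methyl]-2-hydroxybenzoate
Conditions: 8 (1.1 equiv), DCC (1.1 equiv), DMAP (5 mol %), CH2Cl2, −20 → 0 °C
Reagents that add atoms: none
Why: Steglich esterification should acylate only the 4-hydroxyl of ring B, since the 2-hydroxyl is locked in a hydrogen bond to the adjacent ester carbonyl and is far less nucleophilic, while low temperature and little DMAP guard the ynoate against isomerisation.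

Step 13
Reactants: 22 methyl 4-{[4-(2-heptyl-1,3-dioxolan-2-yl)but-2-ynoyl]oxy}-6-[(2-heptyl-1,3-dioxolan-2-yl)methyl]-2-hydroxybenzoate; 21 1-methoxy-1,3-bis(trimethylsilyloxy)buta-1,3-diene
Product: 26 methyl 4-({6-[(2-heptyl-1,3-dioxolan-2-yl)methyl]-2,4-dihydroxybenzoyl}oxy)-6-[(2-heptyl-1,3-dioxolan-2-yl)methyl]-2-hydroxybenzoate, via trimethylsilyl ether 23 (not isolated), via cyclohexadiene cycloadduct 24 (not isolated), via bis-silylated arene 25 (not isolated)
Conditions: N,O-bis(trimethylsilyl)acetamide (1.2 equiv), toluene, 60 °C, 1 h; 21 (3 equiv, in two portions), 100 °C, sealed tube, 24–48 h; 5 % aq. citric acid–THF, 0 °C → rt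
Reagents that add atoms: none
Why: The cycloaddition is a polar, asynchronous [4+2] (Diels–Alder) in which the unsubstituted terminus of 21, the carbon of highest HOMO coefficient, bonds first to the electrophilic beta-carbon of the ynoate (the future carbon 6 of ring A) and the ketene acetal carbon then bonds to the alpha-carbon (carbon 1 of ring A), so ring A closes as a six-membered carbocycle by intermolecular [4+2] annulation. The closest known reaction type is the Diels–Alder/aromatisation of 1,1,3-trioxygenated butadienes with acetylenic esters to give resorcylates; beta-alkyl ynoates are slow and need heat, which is why the electron-poor aryl ester (lower LUMO than an alkyl ester) and an excess of diene are used. Cycloadduct 24 collapses at its mixed ketal carbon (carbon 2 of ring A) with loss of methoxytrimethylsilane to a cross-conjugated dienone that tautomerises to the phenol, so the only stereocentre formed (the mixed ketal carbon, racemic) is erased and the ketene acetal geometry of 21 is immaterial. The selectivity required is regiochemical and is secured by the matched polarisation of the two partners, which puts the ketene-acetal-derived hydroxyl on carbon 2 of ring A next to the ester and the enol-ether-derived one on carbon 4. Prior silylation of the ring B 2-hydroxyl stops it from protonating the diene, the dioxolanes and both esters tolerate neutral thermal conditions, and the mild aqueous acid of the work-up should cleave only the aryl O–Si bonds.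

Step 14
Reactants: 26 methyl 4-({6-[(2-heptyl-1,3-dioxolan-2-yl)methyl]-2,4-dihydroxybenzoyl}oxy)-6-[(2-heptyl-1,3-dioxolan-2-yl)methyl]-2-hydroxybenzoate
Product: 27 methyl 4-{[2,4-dihydroxy-6-(2-oxononyl)benzoyl]oxy}-2-hydroxy-6-(2-oxononyl)benzoate (target)
Conditions: 1 M aq. HCl–THF (1:4), rt, monitored and stopped at full conversion
Reagents that add atoms: water, O
Why: Acid-catalysed ketal hydrolysis should free both ketones in dilute acid at room temperature, conditions under which the aryl ester, the methyl ester and the free phenols are expected to persist.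

Compound list
1 | methyl 3-oxodecanoate | CCCCCCCC(=O)CC(=O)OC | starting material
2 | methyl 2-(2-heptyl-1,3-dioxolan-2-yl)acetate | CCCCCCCC1(CC(=O)OC)OCCO1 | intermediate
3 | [2-(2-heptyl-1,3-dioxolan-2-yl)-1-methoxyethoxy]bis(2-methylpropyl)aluminium (racemic hemiacetal, formed in the flask) | CCCCCCCC1(CC(OC)O[Al](CC(C)C)CC(C)C)OCCO1 | intermediate
4 | 2-(2-heptyl-1,3-dioxolan-2-yl)acetaldehyde | CCCCCCCC1(CC=O)OCCO1 | intermediate
5 | 2-heptyl-2-(prop-2-yn-1-yl)-1,3-dioxolane | CCCCCCCC1(CC#C)OCCO1 | intermediate
6 | [3-(2-heptyl-1,3-dioxolan-2-yl)prop-1-yn-1-yl]lithium (formed in the flask) | CCCCCCCC1(CC#C[Li])OCCO1 | intermediate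
7 | lithium 4-(2-heptyl-1,3-dioxolan-2-yl)but-2-ynoate (formed in the flask) | CCCCCCCC1(CC#CC(=O)[O-])OCCO1.[Li+] | intermediate
8 | 4-(2-heptyl-1,3-dioxolan-2-yl)but-2-ynoic acid | CCCCCCCC1(CC#CC(=O)O)OCCO1 | intermediate
9 | methyl orsellinate (methyl 2,4-dihydroxy-6-methylbenzoate) | COC(=O)c1c(C)cc(O)cc1O | starting material
10 | methyl 2,4-bis(benzyloxy)-6-methylbenzoate | COC(=O)c1c(C)cc(OCc2ccccc2)cc1OCc1ccccc1 | intermediate
11 | octanoyl chloride | CCCCCCCC(=O)Cl | starting material
12 | N-methoxy-N-methyloctanamide | CCCCCCCC(=O)N(C)OC | intermediate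
13 | {[3,5-bis(benzyloxy)-2-(methoxycarbonyl)phenyl]methyl}lithium (formed in the flask) | COC(=O)c1c(C[Li])cc(OCc2ccccc2)cc1OCc1ccccc1 | intermediate
14 | lithium alkoxide of methyl 2,4-bis(benzyloxy)-6-{2-hydroxy-2-[methoxy(methyl)amino]nonyl}benzoate (racemic, formed in the flask) | CCCCCCCC(O[Li])(Cc1cc(OCc2ccccc2)cc(OCc2ccccc2)c1C(=O)OC)N(C)OC | intermediate
15 | methyl 2,4-bis(benzyloxy)-6-(2-oxononyl)benzoate | CCCCCCCC(=O)Cc1cc(OCc2ccccc2)cc(OCc2ccccc2)c1C(=O)OC | intermediate
16 | methyl 2,4-bis(benzyloxy)-6-[(2-heptyl-1,3-dioxolan-2-yl)methyl]benzoate | CCCCCCCC1(Cc2cc(OCc3ccccc3)cc(OCc3ccccc3)c2C(=O)OC)OCCO1 | intermediate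
17 | methyl 6-[(2-heptyl-1,3-dioxolan-2-yl)methyl]-2,4-dihydroxybenzoate | CCCCCCCC1(Cc2cc(O)cc(O)c2C(=O)OC)OCCO1 | intermediate
18 | methyl acetoacetate | CC(=O)CC(=O)OC | starting material
19 | methyl 3-(trimethylsilyloxy)but-2-enoate (mixture of double-bond isomers, inconsequential) | COC(=O)C=C(C)O[Si](C)(C)C | intermediate
20 | lithium 1-methoxy-3-(trimethylsilyloxy)buta-1,3-dien-1-olate (formed in the flask) | COC(O[Li])=CC(=C)O[Si](C)(C)C | intermediate
21 | 1-methoxy-1,3-bis(trimethylsilyloxy)buta-1,3-diene (ketene acetal geometry undefined, inconsequential) | COC(O[Si](C)(C)C)=CC(=C)O[Si](C)(C)C | intermediate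
22 | methyl 4-{[4-(2-heptyl-1,3-dioxolan-2-yl)but-2-ynoyl]oxy}-6-[(2-heptyl-1,3-dioxolan-2-yl)methyl]-2-hydroxybenzoate | CCCCCCCC1(CC#CC(=O)Oc2cc(O)c(C(=O)OC)c(CC3(CCCCCCC)OCCO3)c2)OCCO1 | intermediate
23 | methyl 4-{[4-(2-heptyl-1,3-dioxolan-2-yl)but-2-ynoyl]oxy}-6-[(2-heptyl-1,3-dioxolan-2-yl)methyl]-2-(trimethylsilyloxy)benzoate (formed in the flask) | CCCCCCCC1(CC#CC(=O)Oc2cc(O[Si](C)(C)C)c(C(=O)OC)c(CC3(CCCCCCC)OCCO3)c2)OCCO1 | intermediate
24 | 3-[(2-heptyl-1,3-dioxolan-2-yl)methyl]-4-(methoxycarbonyl)-5-(trimethylsilyloxy)phenyl 2-[(2-heptyl-1,3-dioxolan-2-yl)methyl]-6-methoxy-4,6-bis(trimethylsilyloxy)cyclohexa-1,4-diene-1-carboxylate (racemic at the mixed ketal carbon, formed in the flask) | CCCCCCCC1(CC2=C(C(=O)Oc3cc(O[Si](C)(C)C)c(C(=O)OC)c(CC4(CCCCCCC)OCCO4)c3)C(OC)(O[Si](C)(C)C)C=C(O[Si](C)(C)C)C2)OCCO1 | intermediate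
25 | methyl 4-({6-[(2-heptyl-1,3-dioxolan-2-yl)methyl]-2-hydroxy-4-(trimethylsilyloxy)benzoyl}oxy)-6-[(2-heptyl-1,3-dioxolan-2-yl)methyl]-2-(trimethylsilyloxy)benzoate (formed in the flask) | CCCCCCCC1(Cc2cc(O[Si](C)(C)C)cc(O)c2C(=O)Oc2cc(O[Si](C)(C)C)c(C(=O)OC)c(CC3(CCCCCCC)OCCO3)c2)OCCO1 | intermediate
26 | methyl 4-({6-[(2-heptyl-1,3-dioxolan-2-yl)methyl]-2,4-dihydroxybenzoyl}oxy)-6-[(2-heptyl-1,3-dioxolan-2-yl)methyl]-2-hydroxybenzoate | CCCCCCCC1(Cc2cc(O)cc(O)c2C(=O)Oc2cc(O)c(C(=O)OC)c(CC3(CCCCCCC)OCCO3)c2)OCCO1 | intermediate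
27 | methyl 4-{[2,4-dihydroxy-6-(2-oxononyl)benzoyl]oxy}-2-hydroxy-6-(2-oxononyl)benzoate (CNP0110390.0) | CCCCCCCC(=O)Cc1cc(OC(=O)c2c(O)cc(O)cc2CC(=O)CCCCCCC)cc(O)c1C(=O)OC | target

Total step count: 14

Longest linear sequence: 7 steps (steps 1, 2, 3, 4, 12, 13, 14; the ring B branch through steps 5, 7, 8, 9, 12, 13, 14 is equally long).

Steps most likely to fail

Step 13. The beta-alkyl ynoate may react so slowly that other processes win: thermal decay of the diene (silyl migration, adventitious hydrolysis), attack of the nucleophilic diene on the aryl ester, or addition in the reversed orientation. The fallback imports ring A instead of building it, because ester 16 already holds the complete ring A carbon skeleton. It sets out from 16 and 17. Saponification of 16 (KOH, DMSO–H2O, 90 °C) should give potassium 2,4-bis(benzyloxy)-6-[(2-heptyl-1,3-dioxolan-2-yl)methyl]benzoate F1, which careful acidification with acetic acid converts into 2,4-bis(benzyloxy)-6-[(2-heptyl-1,3-dioxolan-2-yl)methyl]benzoic acid F2. Carbodiimide esterification of F2 with the 4-hydroxyl of 17 (DCC, DMAP, CH2Cl2, rt) should give methyl 4-({2,4-bis(benzyloxy)-6-[(2-heptyl-1,3-dioxolan-2-yl)methyl]benzoyl}oxy)-6-[(2-heptyl-1,3-dioxolan-2-yl)methyl]-2-hydroxybenzoate F3. Hydrogenolysis of F3 (H2, Pd/C, EtOAc) comes back to the route at 26.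

Step 12. The ketal may be lost while the strongly acidic ynoic acid 8 is isolated; the activated acid may rearrange to an N-acylurea; DMAP may isomerise the ynoate to the allenoate or add to it; and acylation may run beyond the 4-hydroxyl of ring B. The fallback avoids both the free acid and the carbodiimide. It sets out from alkyne 5, which is lithiated and carboxylated as in step 4 to give 6 and then 7. Without acidification, the dried lithium carboxylate 7 is treated with oxalyl chloride and catalytic DMF (CH2Cl2, 0 °C), a neutral activation that releases no hydrogen chloride, to give 4-(2-heptyl-1,3-dioxolan-2-yl)but-2-ynoyl chloride F4. Crude F4 is added at −40 °C to 17 and 2,6-lutidine in CH2Cl2, which comes back to the route at 22.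

Step 7. The benzylic anion may condense with the ester of unreacted 10, may enolise the Weinreb amide or cleave its N–O bond instead of adding, or lateral deprotonation may be incomplete. The fallback attaches the future ketone carbon first as a carboxyl and adds the heptyl group afterwards. It sets out from 10. Anion 13, made as in step 7, is poured onto excess solid CO2 to give lithium [3,5-bis(benzyloxy)-2-(methoxycarbonyl)phenyl]acetate F5, and acidification (cold 1 M aq. HCl) gives [3,5-bis(benzyloxy)-2-(methoxycarbonyl)phenyl]acetic acid F6. Amidation (MeNH(OMe)·HCl, Et3N, DCC, CH2Cl2) should give methyl 2,4-bis(benzyloxy)-6-{2-[methoxy(methyl)amino]-2-oxoethyl}benzoate F7. Addition of n-C7H15MgBr (THF, −20 → 0 °C), to which the hindered aryl methyl ester should be inert, gives the bromomagnesium alkoxide of methyl 2,4-bis(benzyloxy)-6-{2-hydroxy-2-[methoxy(methyl)amino]nonyl}benzoate F8. On quenching with cold aq. HCl, F8 collapses to the ketone and the fallback comes back to the route at 15.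

Further compounds
F1 | step 13 | potassium 2,4-bis(benzyloxy)-6-[(2-heptyl-1,3-dioxolan-2-yl)methyl]benzoate | CCCCCCCC1(Cc2cc(OCc3ccccc3)cc(OCc3ccccc3)c2C(=O)[O-])OCCO1.[K+]
F2 | step 13 | 2,4-bis(benzyloxy)-6-[(2-heptyl-1,3-dioxolan-2-yl)methyl]benzoic acid | CCCCCCCC1(Cc2cc(OCc3ccccc3)cc(OCc3ccccc3)c2C(=O)O)OCCO1
F3 | step 13 | methyl 4-({2,4-bis(benzyloxy)-6-[(2-heptyl-1,3-dioxolan-2-yl)methyl]benzoyl}oxy)-6-[(2-heptyl-1,3-dioxolan-2-yl)methyl]-2-hydroxybenzoate | CCCCCCCC1(Cc2cc(OCc3ccccc3)cc(OCc3ccccc3)c2C(=O)Oc2cc(O)c(C(=O)OC)c(CC3(CCCCCCC)OCCO3)c2)OCCO1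
F4 | step 12 | 4-(2-heptyl-1,3-dioxolan-2-yl)but-2-ynoyl chloride | CCCCCCCC1(CC#CC(=O)Cl)OCCO1
F5 | step 7 | lithium [3,5-bis(benzyloxy)-2-(methoxycarbonyl)phenyl]acetate | COC(=O)c1c(CC(=O)[O-])cc(OCc2ccccc2)cc1OCc1ccccc1.[Li+]
F6 | step 7 | [3,5-bis(benzyloxy)-2-(methoxycarbonyl)phenyl]acetic acid | COC(=O)c1c(CC(=O)O)cc(OCc2ccccc2)cc1OCc1ccccc1
F7 | step 7 | methyl 2,4-bis(benzyloxy)-6-{2-[methoxy(methyl)amino]-2-oxoethyl}benzoate | CON(C)C(=O)Cc1cc(OCc2ccccc2)cc(OCc2ccccc2)c1C(=O)OC
F8 | step 7 | bromomagnesium alkoxide of methyl 2,4-bis(benzyloxy)-6-{2-hydroxy-2-[methoxy(methyl)amino]nonyl}benzoate (racemic) | CCCCCCCC(O[Mg]Br)(Cc1cc(OCc2ccccc2)cc(OCc2ccccc2)c1C(=O)OC)N(C)OC
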